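Count turnovers, not percent: that was my direction for this flask, a closed, stirred racemate of left-handed and right-handed substrate with reagent and a trace of precatalyst.

| flask | left-handed substrate | right-handed substrate | reagent | precatalyst | remark | time |
|---|---|---|---|---|---|---|
| Tuesday's | 67 mM | 67 mM | 2 equiv | 0.05 mol% | run made earlier |  |
| Wednesday's | 110 mM | 110 mM | 2 equiv | 0.05 mol% | run made earlier |  |
| Monday's | 48 mM | 48 mM | 2 equiv | 0.075 mol% | run made earlier |  |
| flask | 48 mM | 48 mM | 2.00 equiv | 0.05 mol% |  | 2.5 d |

| run | time / d | left-handed substrate / % | right-handed substrate / % | left-handed product / % |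
|---|---|---|---|---|
| Tuesday's | 0.625 | 48.7 | 50.0 | 1.7 |
| Tuesday's | 1.25 | 44.2 | 44.1 | 3.6 |
| Tuesday's | 2.08 | 41.3 | 44.5 | 8.7 |
| Tuesday's | 2.50 | 40.8 | 46.0 | 8.0 |
| Wednesday's | 0.333 | 49.1 | 51.1 | 3.4 |
| Wednesday's | 0.833 | 42.3 | 47.2 | 5.7 |
| Wednesday's | 1.67 | 38.6 | 44.2 | 10.0 |
| Wednesday's | 2.50 | 37.2 | 44.2 | 12.8 |
| Monday's | 0.208 | 50.0 | 46.7 | 0.6 |
| Monday's | 0.500 | 49.0 | 48.1 | 2.2 |
| Monday's | 1.04 | 42.6 | 46.2 | 5.0 |
| Monday's | 2.50 | 39.7 | 44.8 | 6.5 |

(standard deviation of a reading: 1 percentage point)

- free catalyst is single-handed; left-handed substrate and right-handed substrate are mirror images of each other, charged as a racemate, each of them at the stated concentration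
- the earlier runs were read with a standard deviation of 1 percentage point
- candidate steps: free catalyst + left-handed substrate <-> catalyst intermediate A; free catalyst + right-handed substrate <-> catalyst intermediate B; reagent + catalyst intermediate A -> free catalyst + left-handed product; reagent + catalyst intermediate B -> free catalyst + right-handed product; left-handed product <-> right-handed product; reagent + free catalyst -> spent catalyst; precatalyst -> free catalyst
- an excess is the difference of the two amounts in percent of their sum
- an excess is below zero if the other one leads

1. part of the left-handed substrate and right-handed substrate charged together that has reacted at 2.5 d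
2. excess of left-handed product over right-handed product in the product at 2.5 d
3. excess of right-handed substrate over left-handed substrate among what is left of the two at 2.5 d

At 2.50 d the substrate readings left 13.2% reacted in Tuesday's run and 18.6% in Wednesday's. That looked wrong, since both runs had 0.05 mol% of precatalyst and 2 equiv of reagent, and a catalyst good for a fixed count of turns would have taken the same percent of each charge.

So I took N, the substrate turned over per catalyst charged by that time: twice the reacted part over the loading, since the two substrates together are twice the charge the loading is counted on. Tuesday's run read N = 528 and Wednesday's 744, so the count was higher in the stronger solution, and the contradiction went.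

In powers of ten, N rose by 0.149 while concentration rose by 0.215, a slope of 0.692. Followed down to 48 mM, that line gave N = 419. Monday's run, at that concentration but at 0.075 mol%, read 15.5% reacted, so N48 = 413, a single reading, with the scatter of its two substrate values, of the turnover number at this concentration. The two readings stood close across different loadings, so I treated N as independent of loading. For this flask at 0.05 mol% I reckoned 10.3% reacted.

The forecast, which held that “Conversion levels off in every run, so the catalyst dies before the substrate runs out”, gave 10% reacted, with excesses of 32% in the product and 3.6% in the substrate.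

    free catalyst + left-handed substrate ⇌ catalyst intermediate A (K = 5.70 /M, k = 9.30 /M/s)
    free catalyst + right-handed substrate ⇌ catalyst intermediate B (K = 6.90 /M, k = 280 /M/s)
    reagent + catalyst intermediate A → free catalyst + left-handed product (k = 0.760 /M/s)
    reagent + catalyst intermediate B → free catalyst + right-handed product (k = 0.300 /M/s)
    left-handed product ⇌ right-handed product (k = 3.30 × 10⁻⁶ /s)
    reagent + free catalyst → spent catalyst (k = 6.90 × 10⁻⁴ /M/s)
    precatalyst → free catalyst (k = 1.20 × 10⁻⁵ /s)

The flask gave 9.16% reacted, with excesses of 14.1% in the product and 3.24% in the substrate. At 2.50 d spent catalyst stood at 89.2% of the catalyst charged, while 91% of the reagent was left. That result means N = 366, lower than Monday's reading of 413. For the neighbour flask at 0.085 mol%, N48 gave 17.6% reacted and this flask's N gave 15.6%, and the neighbour reached 15.0%.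

Readings and results come from a simulation with made-up constants; scatter was added.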